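**Remark (assumption on the chemistry).** The SMILES is taken as written: the exocyclic enol‑lactone alkene is E (chain cis to the hydroxyl‑bearing ring carbon, trans to the ring oxygen), the stereocentre is S, and both chain alkenes are E. Numbering used below: furan C1–C4 (chain on C3); chain C5–C20 with methyls C9 (on C8), C14 (on C13) and C19 (on C18); lactone O1, C21 (ylidene carbon), C22 (C–OH), C23 (C–CH3, methyl C25), C24 (C=O).

## Structural features

The target 27 is a linear C25 furanosesterterpenoid: a 3‑substituted furan and a 3‑methyltetronic acid sit at the two ends of a thirteen‑carbon chain (C5–C20) that carries three methyl branches. The chain joins the lactone through an exocyclic, trisubstituted enol‑lactone alkene C20=C21 of E geometry, in which C18 lies cis to C22 and trans to O1. This is the isomer that suffers allylic strain with the C22 oxygen, so it is not the one that condensation–elimination or equilibration delivers. The only stereocentre, C18 (S), is directly attached to C20; it bears H, CH3 and two carbon chains and has no heteroatom to help set it. The middle of the chain is a skipped diene, C8=C10 and C12=C13 (both E, both trisubstituted), around the doubly allylic C11; base, acid or radicals can move it into conjugation. Fragile groups are the acid‑sensitive furan, the vinylogous acid, and the enol lactone, which is open to nucleophiles and to E→Z isomerisation by acid, light, iodine or reversible conjugate addition. The real difficulty is the E‑configured C20=C21 alkene together with the adjacent C18 stereocentre; the skipped diene is the second problem.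

## Logic of the disconnections

**27 ⇒ 26.** Cut: the O–CH2 bond of the 2‑silylethyl ether on the C22 oxygen. The acidic OH would quench the organometallics of the key step, and it must be unmasked without acid, thiolate or halide nucleophiles so that the E alkene, furan and skipped diene are not put at risk. No skeletal gain. Demand: a fluoride‑triggered cleavage mild enough to leave C20=C21 untouched.

**26 ⇒ 16 + 23 (key).** Cut: the C18–C20 σ‑bond between the stereocentre and the exocyclic alkene carbon. This avoids making C20=C21 by condensation (which leads to the Z isomer) and avoids an α‑methyl aldehyde. Gain: a convergent union of a chain half whose only stereocentre is an unactivated secondary carbon (16) with a small heterocycle that already holds the E geometry (23). Demand: the sp3–sp2 coupling must proceed with retention at both carbons and without β‑hydride elimination.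

**23 ⇒ 22.** Cut: O1–C21 and C20–I. Anti addition of the carboxylate oxygen and iodine across a terminal alkyne places iodine trans to O1, which is exactly the site C18 must occupy. Gain: the E problem is reduced to a cis relationship of carboxyl and alkyne across C22=C23. Demand: 5‑exo‑dig closure must win over 6‑endo‑dig closure.

**22 ⇒ 21.** Cut: the C20–C21 bond (one‑carbon homologation of a latent aldehyde at C21). In 21, C24 and C21 are members of one five‑membered ring, so after ring opening the acid and the new alkyne are necessarily cis. Demand: the homologation must not add to or isomerise the tetrasubstituted alkene.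

**21 ⇒ 20 ⇒ 19 ⇒ 17.** Cuts: C21–OH (oxidation of the ring CH2), the ether bond on the C22 oxygen, and the lactone O1–C21 bond. The heterocycle is traced to a commodity β‑keto ester. Demand: oxidation at C21 and not at C23.

**16 ⇒ 15 ⇒ 12 + 13.** Cuts: C18–I (made from C18–O with inversion) and C16–C17 (opening of 13 at its CH2 terminus). Gain: the stereocentre is bought, not made. Demand: clean inversion in the C–O to C–I exchange and no attack at the substituted carbon of 13.

**12 ⇒ 11 ⇒ 8 + 9.** Cuts: C16–Br, then C11–C12 and C13–C14. The skipped diene is formed by joining an alkenyl‑metal to an allylic chloride, and the C12=C13 geometry comes from a syn methyl–metal addition to the terminal alkyne of 9. Demand: coupling at the unsubstituted allyl terminus with retention of both alkenes.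

**8 ⇒ 7 ⇒ 5.** Cuts: C11–Cl, then C10–C11 (a one‑carbon electrophile) and C8–C9 (the same syn methyl–metal addition). Demand: regio‑ and stereoselective methylmetalation in the presence of the furan.

**5 ⇒ 4 ⇒ 1 + 2.** Cuts: the alkynyl C–Si bond and the C3–C5 bond (sp2–sp3 coupling onto the furan). Demand: a silyl cap so that the alkyne C–H does not quench the Grignard reagent.

## Other disconnections considered

**Alternative 1:** (the first that comes to mind) Cut C20=C21 as a carbonyl condensation. The C21 anion of 20 would add to the α‑methyl aldehyde A1 to give aldol A2, and sulfonylation/base elimination would form the alkene. The elimination runs by E1cB through a C21 carbanion, so the geometry is set by product stability. That places the chain syn to O1 and should give mainly the 5Z isomer A3, because the E isomer has allylic strain between C18 and the C22 alkoxy group. In addition, A1 carries the only stereocentre α to a formyl group and meets a strongly basic enolate. The chosen plan never makes C20 a carbonyl carbon and transfers a preformed E geometry.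

**Alternative 2:** Cut C20=C21 as a Wittig olefination of the cyclic anhydride A4 with the unstabilised, β‑branched ylide A5. The two anhydride carbonyls (C21 and C24) differ only by vinylogous donation from the alkoxy group, so regiocontrol rests on a small electronic bias. No element of the structure dictates which way the oxaphosphetane collapses, so the enol‑lactone geometry is uncontrolled and should drift toward Z. A basic ylide may also simply open the anhydride. Step count would be comparable, but the stereochemical issue stays unsolved, whereas the chosen coupling is stereospecific at both carbons.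

**Alternative 3:** Cut O1–C21 as a 5‑exo‑dig cycloisomerisation (AgNO3 or AuCl(PPh3)/AgOTf) of the chain‑bearing enynoic acid A6. Anti addition of O1 and H across C20≡C21 puts H trans to O1 and therefore C18 cis to O1, which is again A3. The E isomer would need a formal syn hydro‑acyloxylation, available only as a three‑step detour (syn hydrostannation, iododestannylation, CuI‑catalysed O‑vinylation). A6 also needs a propargylic stereocentre that costs more steps than buying 13. The chosen plan uses the same anti addition with iodine as the second addend, so the position trans to O1 becomes the attachment point for C18.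

Key step: step 14

## Route

Step 1
Reactants: 1 (5-chloropent-1-yn-1-yl)trimethylsilane; 2 3-bromofuran
Product: 4 [5-(furan-3-yl)pent-1-yn-1-yl]trimethylsilane, via Grignard reagent 3 (not isolated)
Conditions: Mg, BrCH2CH2Br (cat.), THF, reflux; then 2, NiCl2(dppp) (2 mol %), THF, 0 → 50 °C
Reagents that add atoms: none
Why: Kumada–Corriu coupling of a primary alkyl Grignard reagent with a heteroaryl bromide; the silyl cap keeps the alkyne C–H from quenching the Grignard reagent.

Step 2
Reactants: 4 [5-(furan-3-yl)pent-1-yn-1-yl]trimethylsilane
Product: 5 3-(pent-4-yn-1-yl)furan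
Conditions: K2CO3, MeOH, rt
Reagents that add atoms: none
Why: Methoxide‑mediated protodesilylation of an alkynylsilane; the furan is inert to mild base.

Step 3
Reactants: 5 3-(pent-4-yn-1-yl)furan
Product: 7 (2E)-6-(furan-3-yl)-3-methylhex-2-en-1-ol, via alkenylalane 6 (not isolated)
Conditions: Me3Al (2 equiv), Cp2ZrCl2 (0.2 equiv), CH2Cl2, 0 °C → rt; then n-BuLi, THF/hexane, −78 °C; (CH2O)n, −78 °C → rt; aq. potassium sodium tartrate
Reagents that add atoms: trimethylaluminium, C[Al](C)C; formaldehyde (as paraformaldehyde), C=O
Why: Zirconium‑catalysed carboalumination adds CH3 and Al syn across the terminal alkyne with methyl on the internal carbon, which fixes the E geometry at C8=C10. The derived alanate is hydroxymethylated with retention.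

Step 4
Reactants: 7 (2E)-6-(furan-3-yl)-3-methylhex-2-en-1-ol
Product: 8 3-[(4E)-6-chloro-4-methylhex-4-en-1-yl]furan
Conditions: N-chlorosuccinimide, Me2S, CH2Cl2, −30 → 0 °C
Reagents that add atoms: N-chlorosuccinimide, O=C1CCC(=O)N1Cl
Why: Corey–Kim chlorination: SN2 displacement of the alkoxysulfonium ion by chloride gives the primary allylic chloride without allylic transposition, under non‑acidic conditions that spare the furan.

Step 5
Reactants: 9 but-3-yn-1-ol; 8 3-[(4E)-6-chloro-4-methylhex-4-en-1-yl]furan
Product: 11 (3E,6E)-10-(furan-3-yl)-3,7-dimethyldeca-3,6-dien-1-ol, via alkenylalane alkoxide 10 (not isolated)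
Conditions: 9, Me3Al (3 equiv), Cp2ZrCl2 (0.25 equiv), CH2Cl2, 0 °C → rt; then 8, Pd(PPh3)4 (5 mol %), THF, rt; aq. potassium sodium tartrate
Reagents that add atoms: trimethylaluminium, C[Al](C)C
Why: A second syn carboalumination sets the E geometry at C12=C13. Palladium‑catalysed alkenylalane–allyl chloride coupling (Negishi type) joins C11 to C12 at the unsubstituted allyl terminus with retention of both alkene geometries, which gives the E,E skipped diene directly.

Step 6
Reactants: 11 (3E,6E)-10-(furan-3-yl)-3,7-dimethyldeca-3,6-dien-1-ol
Product: 12 3-[(4E,7E)-10-bromo-4,8-dimethyldeca-4,7-dien-1-yl]furan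
Conditions: CBr4, PPh3, CH2Cl2, 0 °C
Reagents that add atoms: carbon tetrabromide, BrC(Br)(Br)Br
Why: Appel bromination of a primary alcohol under neutral conditions; neither the skipped diene nor the furan is touched.

Step 7
Reactants: 12 3-[(4E,7E)-10-bromo-4,8-dimethyldeca-4,7-dien-1-yl]furan; 13 (R)-2-methyloxirane
Product: 15 (2R,6E,9E)-13-(furan-3-yl)-6,10-dimethyltrideca-6,9-dien-2-ol, via Grignard reagent 14 (not isolated)
Conditions: Mg, THF, rt; then CuI (10 mol %), 13 (1.5 equiv), −30 → 0 °C; aq. NH4Cl
Reagents that add atoms: none
Why: Copper‑catalysed opening of the epoxide at its CH2 terminus by the homoallylic Grignard reagent forms C16–C17. The stereocentre of 13 is not involved, so the alcohol is R.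

Step 8
Reactants: 15 (2R,6E,9E)-13-(furan-3-yl)-6,10-dimethyltrideca-6,9-dien-2-ol
Product: 16 3-[(4E,7E,12S)-12-iodo-4,8-dimethyltrideca-4,7-dien-1-yl]furan
Conditions: PPh3, I2, N-methylimidazole, CH2Cl2, −10 °C, 1 h
Reagents that add atoms: iodine, II
Why: Appel‑type iodination: iodide displaces the alkoxyphosphonium leaving group by SN2 with inversion (R alcohol to S iodide). Low temperature and short contact time limit iodide–iodide exchange.

Step 9
Reactants: 17 ethyl 2-methyl-3-oxobutanoate
Product: 19 4-hydroxy-3-methylfuran-2(5H)-one, via bromo keto ester 18 (not isolated)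
Conditions: Br2, CHCl3, 0 °C → rt, 16 h; then neat, 110–120 °C
Reagents that add atoms: none
Why: Bromination, with HBr‑mediated equilibration to the terminal (C4) bromide, followed by thermal lactonisation: the ester oxygen displaces bromide and bromoethane is lost. This is the classical tetronic acid synthesis.

Step 10
Reactants: 19 4-hydroxy-3-methylfuran-2(5H)-one
Product: 20 3-methyl-4-[2-(trimethylsilyl)ethoxy]furan-2(5H)-one
Conditions: Me3SiCH2CH2OH, PPh3, iPrO2CN=NCO2iPr, THF, 0 °C → rt
Reagents that add atoms: 2-(trimethylsilyl)ethanol, C[Si](C)(C)CCO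
Why: Mitsunobu O‑alkylation of the vinylogous acid at the C22 oxygen; the 2‑silylethyl group is stable to base and organometallics and is removable by fluoride.

Step 11
Reactants: 20 3-methyl-4-[2-(trimethylsilyl)ethoxy]furan-2(5H)-one
Product: 21 5-hydroxy-3-methyl-4-[2-(trimethylsilyl)ethoxy]furan-2(5H)-one (racemic)
Conditions: KN(SiMe3)2, THF, −78 °C; then 2-(benzenesulfonyl)-3-phenyloxaziridine, −78 °C; aq. NH4Cl
Reagents that add atoms: 2-(benzenesulfonyl)-3-phenyloxaziridine, O=S(=O)(c1ccccc1)N1OC1c1ccccc1
Why: Davis oxidation of the vinylogous enolate. Oxygen is delivered to the ring CH2 (C21) because the other nucleophilic terminus, C23, is fully substituted and its attack would break the vinylogous ester conjugation. The new stereocentre is irrelevant because it is destroyed in step 12.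

Step 12
Reactants: 21 5-hydroxy-3-methyl-4-[2-(trimethylsilyl)ethoxy]furan-2(5H)-one
Product: 22 (2E)-2-methyl-3-[2-(trimethylsilyl)ethoxy]pent-2-en-4-ynoic acid
Conditions: (MeO)2P(O)CHN2, KOtBu (2.2 equiv), THF, −78 °C → rt; cold aq. HCl to pH 3
Reagents that add atoms: dimethyl (diazomethyl)phosphonate, COP(=O)(OC)C=[N+]=[N-]
Why: Seyferth–Gilbert homologation: base opens the cyclic pseudo‑acid to the formyl carboxylate, whose non‑enolisable aldehyde is converted to the terminal alkyne. Because C21 and C24 came from one ring, alkyne and carboxyl are cis across C22=C23.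

Step 13
Reactants: 22 (2E)-2-methyl-3-[2-(trimethylsilyl)ethoxy]pent-2-en-4-ynoic acid
Product: 23 (5E)-5-(iodomethylidene)-3-methyl-4-[2-(trimethylsilyl)ethoxy]furan-2(5H)-one
Conditions: I2, NaHCO3, MeCN, 0 °C → rt, dark; aq. Na2S2O3
Reagents that add atoms: iodine, II
Why: Iodolactonisation: the carboxylate attacks the iodonium‑activated terminal alkyne in a 5‑exo‑dig mode, anti to iodine, so iodine ends trans to O1 (E). The ring closed here is the lactone of the target.

Step 14
Reactants: 16 3-[(4E,7E,12S)-12-iodo-4,8-dimethyltrideca-4,7-dien-1-yl]furan; 23 (5E)-5-(iodomethylidene)-3-methyl-4-[2-(trimethylsilyl)ethoxy]furan-2(5H)-one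
Product: 26 (5E)-5-[(2S,6E,9E)-13-(furan-3-yl)-2,6,10-trimethyltrideca-6,9-dien-1-ylidene]-3-methyl-4-[2-(trimethylsilyl)ethoxy]furan-2(5H)-one, via secondary alkyllithium 24 (not isolated), via mixed dialkylzinc 25 (not isolated)
Conditions: 16 added to t-BuLi (2.2 equiv), pentane/Et2O 3:2, −100 °C, about 1 min; Me3SiCH2ZnBr·LiBr (1.1 equiv), THF, −100 → −30 °C; then 23 (0.7 equiv), Pd2I2(PtBu3)2 (3 mol %), toluene, −25 °C → rt
Reagents that add atoms: none
Why: Stereoretentive Negishi cross‑coupling of a configurationally defined secondary alkylzinc. Iodine–lithium exchange at −100 °C goes through an iodine ate complex with retention, and the unstabilised alkyllithium 24 is trapped within about a minute by front‑side transmetalation to zinc, giving 25, which is configurationally stable at the coupling temperature. Zerovalent palladium inserts into the vinylic C20–I bond of 23 with retention of the E geometry, the secondary alkyl group passes from zinc to palladium with retention, and the bulky electron‑rich phosphine makes reductive elimination faster than β‑hydride elimination, so neither chain walking nor E/Z scrambling is expected. The closest known reaction type is the palladium‑catalysed coupling of enantioenriched open‑chain secondary alkylzinc reagents (made from secondary alkyl iodides by exchange and transmetalation) with alkenyl iodides. No ring is closed. No stereocentre is created: C18 is carried over from 13 through one inversion (step 8) and three retentive events, and the E geometry is carried over from the anti iodolactonisation of step 13. The selectivities needed are retention at C18 (secured by the very low temperature and by the absence of an adjacent heteroatom or π‑system; the trisubstituted C12=C13 alkene is too hindered for 5‑exo carbolithiation at −100 °C) and attack at C–I in preference to the lactone carbonyl (an alkylzinc does not add to esters). The Me3SiCH2 group on zinc is a non‑transferable ligand.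

Step 15
Reactants: 26 (5E)-5-[(2S,6E,9E)-13-(furan-3-yl)-2,6,10-trimethyltrideca-6,9-dien-1-ylidene]-3-methyl-4-[2-(trimethylsilyl)ethoxy]furan-2(5H)-one
Product: 27 (5E)-5-[(2S,6E,9E)-13-(furan-3-yl)-2,6,10-trimethyltrideca-6,9-dien-1-ylidene]-4-hydroxy-3-methylfuran-2(5H)-one
Conditions: Bu4NF, THF, 0 °C → rt; then cold 0.5 M aq. HCl to pH 3, extraction, exclusion of light
Reagents that add atoms: none
Why: Fluoride attacks silicon and the 2‑silylethyl group fragments to ethene and Me3SiF, releasing the tetronate anion, which is protonated on mild acidification. No acid strong enough to harm the furan and no nucleophile able to add reversibly to C20 is present, so the E alkene should persist.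

## Compound list

1 | (5-chloropent-1-yn-1-yl)trimethylsilane | C[Si](C)(C)C#CCCCCl | starting material
2 | 3-bromofuran | Brc1ccoc1 | starting material
3 | [5-(trimethylsilyl)pent-4-yn-1-yl]magnesium chloride | C[Si](C)(C)C#CCCC[Mg]Cl | intermediate
4 | [5-(furan-3-yl)pent-1-yn-1-yl]trimethylsilane | C[Si](C)(C)C#CCCCc1ccoc1 | intermediate
5 | 3-(pent-4-yn-1-yl)furan | C#CCCCc1ccoc1 | intermediate
6 | [(1E)-5-(furan-3-yl)-2-methylpent-1-en-1-yl]dimethylalumane | C[Al](C)/C=C(\C)CCCc1ccoc1 | intermediate
7 | (2E)-6-(furan-3-yl)-3-methylhex-2-en-1-ol | OC/C=C(\C)CCCc1ccoc1 | intermediate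
8 | 3-[(4E)-6-chloro-4-methylhex-4-en-1-yl]furan | ClC/C=C(\C)CCCc1ccoc1 | intermediate
9 | but-3-yn-1-ol | C#CCCO | starting material
10 | dimethylaluminium (3E)-4-(dimethylalumanyl)-3-methylbut-3-en-1-olate | C[Al](C)OCC/C(C)=C/[Al](C)C | intermediate
11 | (3E,6E)-10-(furan-3-yl)-3,7-dimethyldeca-3,6-dien-1-ol | OCC/C(C)=C/C/C=C(\C)CCCc1ccoc1 | intermediate
12 | 3-[(4E,7E)-10-bromo-4,8-dimethyldeca-4,7-dien-1-yl]furan | BrCC/C(C)=C/C/C=C(\C)CCCc1ccoc1 | intermediate
13 | (R)-2-methyloxirane | C[C@@H]1CO1 | starting material
14 | [(3E,6E)-10-(furan-3-yl)-3,7-dimethyldeca-3,6-dien-1-yl]magnesium bromide | Br[Mg]CC/C(C)=C/C/C=C(\C)CCCc1ccoc1 | intermediate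
15 | (2R,6E,9E)-13-(furan-3-yl)-6,10-dimethyltrideca-6,9-dien-2-ol | C[C@@H](O)CCC/C(C)=C/C/C=C(\C)CCCc1ccoc1 | intermediate
16 | 3-[(4E,7E,12S)-12-iodo-4,8-dimethyltrideca-4,7-dien-1-yl]furan | C[C@H](I)CCC/C(C)=C/C/C=C(\C)CCCc1ccoc1 | intermediate
17 | ethyl 2-methyl-3-oxobutanoate | CCOC(=O)C(C)C(C)=O | starting material
18 | ethyl 4-bromo-2-methyl-3-oxobutanoate | CCOC(=O)C(C)C(=O)CBr | intermediate
19 | 4-hydroxy-3-methylfuran-2(5H)-one | CC1=C(O)COC1=O | intermediate
20 | 3-methyl-4-[2-(trimethylsilyl)ethoxy]furan-2(5H)-one | CC1=C(OCC[Si](C)(C)C)COC1=O | intermediate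
21 | 5-hydroxy-3-methyl-4-[2-(trimethylsilyl)ethoxy]furan-2(5H)-one (racemic) | CC1=C(OCC[Si](C)(C)C)C(O)OC1=O | intermediate
22 | (2E)-2-methyl-3-[2-(trimethylsilyl)ethoxy]pent-2-en-4-ynoic acid | C#C/C(OCC[Si](C)(C)C)=C(/C)C(=O)O | intermediate
23 | (5E)-5-(iodomethylidene)-3-methyl-4-[2-(trimethylsilyl)ethoxy]furan-2(5H)-one | CC1=C(OCC[Si](C)(C)C)/C(=C\I)OC1=O | intermediate
24 | 3-[(4E,7E,12S)-12-lithio-4,8-dimethyltrideca-4,7-dien-1-yl]furan | C[C@H]([Li])CCC/C(C)=C/C/C=C(\C)CCCc1ccoc1 | intermediate
25 | [(2S,6E,9E)-13-(furan-3-yl)-6,10-dimethyltrideca-6,9-dien-2-yl][(trimethylsilyl)methyl]zinc | C[C@H]([Zn]C[Si](C)(C)C)CCC/C(C)=C/C/C=C(\C)CCCc1ccoc1 | intermediate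
26 | (5E)-5-[(2S,6E,9E)-13-(furan-3-yl)-2,6,10-trimethyltrideca-6,9-dien-1-ylidene]-3-methyl-4-[2-(trimethylsilyl)ethoxy]furan-2(5H)-one | CC1=C(OCC[Si](C)(C)C)/C(=C\[C@@H](C)CCC/C(C)=C/C/C=C(\C)CCCc2ccoc2)OC1=O | intermediate
27 | (5E)-5-[(2S,6E,9E)-13-(furan-3-yl)-2,6,10-trimethyltrideca-6,9-dien-1-ylidene]-4-hydroxy-3-methylfuran-2(5H)-one | CC1=C(O)/C(=C\[C@@H](C)CCC/C(C)=C/C/C=C(\C)CCCc2ccoc2)OC1=O | target

## Step count and least certain steps

Total step count: 15. Longest linear sequence: 10 steps (steps 1–8, 14, 15, from 1 and 2). The lactone branch (steps 9–13) is 5 steps before the convergence.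

**Step 14 (key step).** The most likely failure is erosion of configuration at C18, either through radical leakage during the iodine–lithium exchange or through epimerisation of the unstabilised secondary alkyllithium if it is not trapped fast enough. A second failure mode is β‑hydride elimination and reinsertion on palladium, which would reduce the vinyl iodide and give chain‑walked product. The fallback sets out from 12 and comes back at 26; it makes the carbon–metal bond without an alkyllithium and sets C18 by catalyst control. The Grignard reagent 14 (made from 12 as in step 7) is allylated with allyl bromide (CuI cat., THF, 0 °C) to the terminal triene 3-[(4E,7E)-4,8-dimethyltrideca-4,7,12-trien-1-yl]furan F1. Copper‑catalysed enantioselective Markovnikov hydroboration of the monosubstituted alkene (CuCl, a P‑stereogenic bisphosphine such as QuinoxP* in the enantiomer that gives the S product, B2pin2, KOtBu, MeOH, THF) leaves the trisubstituted alkenes untouched and gives the secondary boronic ester 2-[(2S,6E,9E)-13-(furan-3-yl)-6,10-dimethyltrideca-6,9-dien-2-yl]-4,4,5,5-tetramethyl-1,3,2-dioxaborolane F2. Activation with t-BuLi at −78 °C and boron‑to‑zinc exchange with ZnCl2, which is stereoretentive, gives chloro[(2S,6E,9E)-13-(furan-3-yl)-6,10-dimethyltrideca-6,9-dien-2-yl]zinc F3. This is coupled with 23 under the palladium conditions of step 14 to rejoin the route at 26.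

**Step 13.** Two processes may compete: 6‑endo‑dig closure to an iodopyranone, and iodine‑ or light‑mediated E→Z isomerisation of the strained vinyl iodide (iodine sits next to the C22 alkoxy group). The fallback sets out from 22 and comes back at 23; it replaces iodonium activation by a palladium‑mediated anti acyloxystannylation. The acid 22 is converted with (Bu3Sn)2O (toluene, azeotropic drying) into tributylstannyl (2E)-2-methyl-3-[2-(trimethylsilyl)ethoxy]pent-2-en-4-ynoate F4. Pd(PPh3)4 (5 mol %, THF, rt) then effects 5‑exo cyclisation with transfer of tin to the terminal carbon trans to O1, giving (5E)-3-methyl-5-[(tributylstannyl)methylidene]-4-[2-(trimethylsilyl)ethoxy]furan-2(5H)-one F5. Iododestannylation (I2, CH2Cl2, 0 °C) proceeds with retention to 23.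

**Step 12.** The diazophosphonate anion may attack the closed lactone if ring opening of the pseudo‑acid is incomplete, and alkoxide may add to the conjugated diazoalkene intermediate instead of the desired carbene 1,2‑shift. The fallback sets out from 21 and comes back at 22; it uses olefination followed by elimination. Wittig chloromethylenation of the ring‑opened formyl carboxylate (Ph3P=CHCl from the phosphonium chloride and KOtBu, 2.2 equiv, THF, 0 °C) gives (2E)-5-chloro-2-methyl-3-[2-(trimethylsilyl)ethoxy]penta-2,4-dienoic acid F6 as a mixture at the new C4=C5 alkene, which is of no consequence. Dehydrochlorination with LiN(iPr)2 (3.2 equiv, THF, −78 → 0 °C) and acid quench gives 22.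

**Step 11.** Oxygen transfer may occur at C23 instead of C21, and the ring‑opened formyl carboxylate formed in situ may be consumed by aldol addition of unreacted enolate. The fallback sets out from 20 and comes back at 21; it oxidises a neutral silyloxyfuran instead of an enolate. Silylation (tBuMe2SiOSO2CF3, Et3N, CH2Cl2, 0 °C) gives tert-butyl(dimethyl)({3-methyl-4-[2-(trimethylsilyl)ethoxy]furan-2-yl}oxy)silane F7. Dimethyldioxirane (acetone, −78 °C) epoxidises the electron‑rich C21=C22 enol ether bond, the epoxide opens with silyl transfer to the carboxylate, and aqueous work‑up closes the pseudo‑acid to 21.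

## Further compounds

F1 | step 14 | 3-[(4E,7E)-4,8-dimethyltrideca-4,7,12-trien-1-yl]furan | C=CCCC/C(C)=C/C/C=C(\C)CCCc1ccoc1
F2 | step 14 | 2-[(2S,6E,9E)-13-(furan-3-yl)-6,10-dimethyltrideca-6,9-dien-2-yl]-4,4,5,5-tetramethyl-1,3,2-dioxaborolane | C[C@H](B1OC(C)(C)C(C)(C)O1)CCC/C(C)=C/C/C=C(\C)CCCc1ccoc1
F3 | step 14 | chloro[(2S,6E,9E)-13-(furan-3-yl)-6,10-dimethyltrideca-6,9-dien-2-yl]zinc | C[C@H]([Zn]Cl)CCC/C(C)=C/C/C=C(\C)CCCc1ccoc1
F4 | step 13 | tributylstannyl (2E)-2-methyl-3-[2-(trimethylsilyl)ethoxy]pent-2-en-4-ynoate | C#C/C(OCC[Si](C)(C)C)=C(/C)C(=O)O[Sn](CCCC)(CCCC)CCCC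
F5 | step 13 | (5E)-3-methyl-5-[(tributylstannyl)methylidene]-4-[2-(trimethylsilyl)ethoxy]furan-2(5H)-one | CC1=C(OCC[Si](C)(C)C)/C(=C\[Sn](CCCC)(CCCC)CCCC)OC1=O
F6 | step 12 | (2E)-5-chloro-2-methyl-3-[2-(trimethylsilyl)ethoxy]penta-2,4-dienoic acid (mixture at C4=C5) | ClC=C/C(OCC[Si](C)(C)C)=C(/C)C(=O)O
F7 | step 11 | tert-butyl(dimethyl)({3-methyl-4-[2-(trimethylsilyl)ethoxy]furan-2-yl}oxy)silane | Cc1c(OCC[Si](C)(C)C)coc1O[Si](C)(C)C(C)(C)C
A1 | alternative 1 | (2S,6E,9E)-13-(furan-3-yl)-2,6,10-trimethyltrideca-6,9-dienal | O=C[C@@H](C)CCC/C(C)=C/C/C=C(\C)CCCc1ccoc1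
A2 | alternative 1 | 5-[(2S,6E,9E)-13-(furan-3-yl)-1-hydroxy-2,6,10-trimethyltrideca-6,9-dien-1-yl]-3-methyl-4-[2-(trimethylsilyl)ethoxy]furan-2(5H)-one (mixture at the two new centres) | CC1=C(OCC[Si](C)(C)C)C(C(O)[C@@H](C)CCC/C(C)=C/C/C=C(\C)CCCc2ccoc2)OC1=O
A3 | alternative 1 | (5Z)-5-[(2S,6E,9E)-13-(furan-3-yl)-2,6,10-trimethyltrideca-6,9-dien-1-ylidene]-3-methyl-4-[2-(trimethylsilyl)ethoxy]furan-2(5H)-one | CC1=C(OCC[Si](C)(C)C)/C(=C/[C@@H](C)CCC/C(C)=C/C/C=C(\C)CCCc2ccoc2)OC1=O
A4 | alternative 2 | 3-methyl-4-[2-(trimethylsilyl)ethoxy]furan-2,5-dione | CC1=C(OCC[Si](C)(C)C)C(=O)OC1=O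
A5 | alternative 2 | [(2S,6E,9E)-13-(furan-3-yl)-2,6,10-trimethyltrideca-6,9-dien-1-ylidene]triphenyl-λ5-phosphane | C[C@H](C=P(c1ccccc1)(c1ccccc1)c1ccccc1)CCC/C(C)=C/C/C=C(\C)CCCc1ccoc1
A6 | alternative 3 | (2E,6S,10E,13E)-17-(furan-3-yl)-2,6,10,14-tetramethyl-3-[2-(trimethylsilyl)ethoxy]heptadeca-2,10,13-trien-4-ynoic acid | OC(=O)/C(C)=C(OCC[Si](C)(C)C)\C#C[C@@H](C)CCC/C(C)=C/C/C=C(\C)CCCc1ccoc1
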